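**Retrosynthetic overview**

1. Target 23 comes from the protected isoflavone 22 by acidic methanolysis of two MOM ethers and one TBS ether.
2. 22 comes from formyl ketone 20 by closing ring C (the pyranone) last, through O1–C8a. The strategy rests on C8a of ring A being ortho to the C4 carbonyl and meta to the C5 and C7 oxygens, so a fluorine placed at C8a can be displaced by the enolate oxygen that becomes O1.
3. 20 comes from deoxybenzoin 19 by Claisen C-formylation (supplies C2); 19 comes from aryllithium 17 and Weinreb amide 16 (C4–C4a bond), ring B arriving with 4-hydroxyphenylacetic acid.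
4. Ring A is bought as 3-fluoro-5-methoxyphenol and filled by three directed ortho-metalations in the order C6 (epoxide 6 from L-valine, which carries the only stereocenter), C8 (prenyl), C4a (acyl).
5. Ring order: rings A and B are purchased arenes; ring C is formed in step 12.

Key step: step 12

Remark: 3-fluoro-5-methoxyphenol (1) is taken as the purchased arene; it is the mono-demethylated form of 1-fluoro-3,5-dimethoxybenzene, and buying it avoids a statistical ether cleavage.

**Route**

Step 1
Reactants: 1 3-fluoro-5-methoxyphenol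
Product: 2 1-fluoro-3-methoxy-5-(methoxymethoxy)benzene
Conditions: MOMCl, i-Pr2NEt, CH2Cl2, 0 °C to rt
Reagents that add atoms: chloromethyl methyl ether (MOMCl), COCCl
Why: O-alkylation of the phenol with the reactive α-chloro ether (Williamson-type MOM ether formation) is routine and installs the acetal oxygen that later steers the ring metalations.

Step 2
Reactants: 3 L-valine
Product: 4 (2S)-2-chloro-3-methylbutanoic acid
Conditions: NaNO2, 6 M aq. HCl, 0 °C to rt
Reagents that add atoms: hydrochloric acid, Cl
Why: Diazotisation of the α-amino acid and chloride substitution proceed with net retention (double inversion through the α-lactone formed by carboxylate participation), so the (S) centre of valine becomes the (S) C–Cl centre.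

Step 3
Reactants: 4 (2S)-2-chloro-3-methylbutanoic acid
Product: 5 (2S)-2-chloro-3-methylbutan-1-ol
Conditions: LiAlH4, Et2O, 0 °C; aqueous work-up
Reagents that add atoms: none
Why: Hydride reduction of the carboxylic acid at 0 °C is faster than displacement of the secondary chloride, and the stereocenter is not involved.

Step 4
Reactants: 5 (2S)-2-chloro-3-methylbutan-1-ol
Product: 6 (2R)-2-(propan-2-yl)oxirane
Conditions: KOH, H2O, rt; product distilled from the mixture
Reagents that add atoms: none
Why: Intramolecular Williamson etherification (3-exo-tet SN2 by the primary alkoxide) inverts the chlorine-bearing carbon and should give the (R)-epoxide.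

Step 5
Reactants: 2 1-fluoro-3-methoxy-5-(methoxymethoxy)benzene; 6 (2R)-2-(propan-2-yl)oxirane
Product: 8 (2S)-1-[4-fluoro-2-methoxy-6-(methoxymethoxy)phenyl]-3-methylbutan-2-ol, via aryllithium 7 (not isolated)
Conditions: n-BuLi, Et2O, 0 °C; then THF, −78 °C, 6, BF3·OEt2; H2O
Reagents that add atoms: none
Why: Directed ortho-metalation in weakly coordinating ether should take place at the ring CH flanked by the OMOM and OMe donors (the future C6), and the aryllithium then opens the BF3-activated epoxide by SN2 attack at its unsubstituted CH2 carbon, so the stereocenter is carried in untouched from 6 and the (R)-epoxide gives the (S)-carbinol.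

Step 6
Reactants: 8 (2S)-1-[4-fluoro-2-methoxy-6-(methoxymethoxy)phenyl]-3-methylbutan-2-ol
Product: 9 tert-butyl({(2S)-1-[4-fluoro-2-methoxy-6-(methoxymethoxy)phenyl]-3-methylbutan-2-yl}oxy)dimethylsilane
Conditions: TBSCl, imidazole, DMAP (cat.), DMF, rt to 40 °C
Reagents that add atoms: tert-butyldimethylsilyl chloride (TBSCl), CC(C)(C)[Si](C)(C)Cl
Why: Silyl ether formation at the secondary alcohol under imidazole catalysis protects it for the two later lithiations and the base-mediated steps without touching the aryl MOM ether.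

Step 7
Reactants: 9 tert-butyl({(2S)-1-[4-fluoro-2-methoxy-6-(methoxymethoxy)phenyl]-3-methylbutan-2-yl}oxy)dimethylsilane; 10 prenyl bromide (1-bromo-3-methylbut-2-ene)
Product: 13 tert-butyl({(2S)-1-[4-fluoro-6-methoxy-2-(methoxymethoxy)-3-(3-methylbut-2-en-1-yl)phenyl]-3-methylbutan-2-yl}oxy)dimethylsilane, via aryllithium 11 (not isolated), via arylcopper 12 (not isolated)
Conditions: s-BuLi, THF, −78 °C; CuBr·SMe2, −78 °C; 10, −78 to −20 °C
Reagents that add atoms: none
Why: Directed ortho-metalation should select the CH between fluorine and the chelating OMOM group (fluorine acidifies both remaining CH positions, but only this one has the MOM oxygens to bind lithium, while the OMe next to the other CH is turned toward it by the neighbouring side chain), and Li-to-Cu transmetalation followed by allylic substitution at the primary carbon of prenyl bromide places the linear prenyl group at the future C8.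

Step 8
Reactants: 14 4-hydroxyphenylacetic acid
Product: 15 2-(4-hydroxyphenyl)-N-methoxy-N-methylacetamide
Conditions: CDI, THF, rt; then MeNHOMe·HCl, rt
Reagents that add atoms: N,O-dimethylhydroxylamine hydrochloride, CNOC.Cl
Why: Activation of the acid as its acyl imidazole and aminolysis by the hydroxylamine (Weinreb amide formation) is faster than acylation of the free phenol.

Step 9
Reactants: 15 2-(4-hydroxyphenyl)-N-methoxy-N-methylacetamide
Product: 16 N-methoxy-2-[4-(methoxymethoxy)phenyl]-N-methylacetamide
Conditions: MOMCl, i-Pr2NEt, CH2Cl2, 0 °C to rt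
Reagents that add atoms: chloromethyl methyl ether (MOMCl), COCCl
Why: MOM ether formation masks the phenol so that it cannot quench the aryllithium of step 10 and is removed together with the other acetal at the end.

Step 10
Reactants: 13 tert-butyl({(2S)-1-[4-fluoro-6-methoxy-2-(methoxymethoxy)-3-(3-methylbut-2-en-1-yl)phenyl]-3-methylbutan-2-yl}oxy)dimethylsilane; 16 N-methoxy-2-[4-(methoxymethoxy)phenyl]-N-methylacetamide
Product: 19 1-{2-fluoro-6-methoxy-4-(methoxymethoxy)-3-(3-methylbut-2-en-1-yl)-5-[(2S)-2-(tert-butyldimethylsilyloxy)-3-methylbutyl]phenyl}-2-[4-(methoxymethoxy)phenyl]ethan-1-one, via aryllithium 17 (not isolated), via lithium hemiaminal adduct 18 (not isolated)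
Conditions: s-BuLi, THF, −78 °C; 16, −78 °C; AcOH, −78 °C to rt
Reagents that add atoms: none
Why: The last ring CH, acidified by the flanking fluorine and methoxy group, is lithiated (directed ortho-metalation) and the aryllithium adds to the amide in a Weinreb ketone synthesis, the chelated tetrahedral adduct preventing over-addition and the −78 °C regime keeping the ortho-fluoro aryllithium from losing LiF.

Step 11
Reactants: 19 1-{2-fluoro-6-methoxy-4-(methoxymethoxy)-3-(3-methylbut-2-en-1-yl)-5-[(2S)-2-(tert-butyldimethylsilyloxy)-3-methylbutyl]phenyl}-2-[4-(methoxymethoxy)phenyl]ethan-1-one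
Product: 20 1-{2-fluoro-6-methoxy-4-(methoxymethoxy)-3-(3-methylbut-2-en-1-yl)-5-[(2S)-2-(tert-butyldimethylsilyloxy)-3-methylbutyl]phenyl}-3-hydroxy-2-[4-(methoxymethoxy)phenyl]prop-2-en-1-one
Conditions: NaH, HCO2Et, THF, 0 °C to rt; AcOH
Reagents that add atoms: ethyl formate, CCOC=O
Why: Crossed Claisen condensation of the deoxybenzoin enolate with the non-enolisable formate ester is driven by formation of the stabilised sodium enolate of the β-keto aldehyde, which is isolated as its enol after mild acidification.

Step 12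
Reactants: 20 1-{2-fluoro-6-methoxy-4-(methoxymethoxy)-3-(3-methylbut-2-en-1-yl)-5-[(2S)-2-(tert-butyldimethylsilyloxy)-3-methylbutyl]phenyl}-3-hydroxy-2-[4-(methoxymethoxy)phenyl]prop-2-en-1-one
Product: 22 6-[(2S)-2-(tert-butyldimethylsilyloxy)-3-methylbutyl]-5-methoxy-7-(methoxymethoxy)-3-[4-(methoxymethoxy)phenyl]-8-(3-methylbut-2-en-1-yl)-4H-chromen-4-one, via potassium enolate 21 (not isolated)
Conditions: K2CO3, anhydrous DMF, 80 °C
Reagents that add atoms: none
Why: Carbonate deprotonates the acidic β-keto aldehyde enol to the potassium enolate 21, whose formyl-derived oxygen adds to C8a to give a Meisenheimer-type anion delocalised into the ortho C4 carbonyl, and loss of fluoride then restores the arene (addition–elimination SNAr). The closest known reaction type is the chromone and flavone synthesis by intramolecular O-arylation of enolates of 1-(2-fluoroaryl)-1,3-dicarbonyl compounds, the oxygen counterpart of the fluoroquinolone ring closure. Ring C closes through a 6-membered transition state, formally a 6-endo-trig conjugate addition of oxygen to the C8a=C4a–C4=O unit followed by β-elimination of fluoride, and only the O1–C8a bond is formed. No stereocenter is created, and the (S)-carbinol carbon in the C6 side chain, held as its TBS ether, is inert to carbonate. The step needs O-arylation at a single carbon, which is secured because fluoride at C8a is the only leaving group, the enolate oxygen reaches it through a 6-membered array whereas the enolate carbon would have to close a 4-membered ring, and the enol isomers equilibrate through the aldehyde tautomer so that all material can adopt the reactive geometry. The C5 and C7 oxygens are meta to C8a and so do not push electron density onto the attacked carbon, and the basic medium leaves the prenyl group, both MOM acetals and the silyl ether untouched.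

Step 13
Reactants: 22 6-[(2S)-2-(tert-butyldimethylsilyloxy)-3-methylbutyl]-5-methoxy-7-(methoxymethoxy)-3-[4-(methoxymethoxy)phenyl]-8-(3-methylbut-2-en-1-yl)-4H-chromen-4-one
Product: 23 7-hydroxy-6-[(2S)-2-hydroxy-3-methylbutyl]-3-(4-hydroxyphenyl)-5-methoxy-8-(3-methylbut-2-en-1-yl)-4H-chromen-4-one
Conditions: HCl (about 1 M) in MeOH, rt to 40 °C
Reagents that add atoms: none
Why: Acid-catalysed acetal exchange removes both aryl MOM groups and methanolysis cleaves the secondary silyl ether, while the C5 methyl ether, the chromone and, at this mild acidity, the prenyl group should persist and the carbinol stereocenter is not touched.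

**Compound list**

1 | 3-fluoro-5-methoxyphenol | COc1cc(O)cc(F)c1 | starting material
2 | 1-fluoro-3-methoxy-5-(methoxymethoxy)benzene | COCOc1cc(F)cc(OC)c1 | intermediate
3 | L-valine | N[C@@H](C(C)C)C(=O)O | starting material
4 | (2S)-2-chloro-3-methylbutanoic acid | CC(C)[C@H](Cl)C(=O)O | intermediate
5 | (2S)-2-chloro-3-methylbutan-1-ol | CC(C)[C@H](Cl)CO | intermediate
6 | (2R)-2-(propan-2-yl)oxirane | CC(C)[C@@H]1CO1 | intermediate
7 | [4-fluoro-2-methoxy-6-(methoxymethoxy)phenyl]lithium | [Li]c1c(OC)cc(F)cc1OCOC | intermediate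
8 | (2S)-1-[4-fluoro-2-methoxy-6-(methoxymethoxy)phenyl]-3-methylbutan-2-ol | CC(C)[C@@H](O)Cc1c(OC)cc(F)cc1OCOC | intermediate
9 | tert-butyl({(2S)-1-[4-fluoro-2-methoxy-6-(methoxymethoxy)phenyl]-3-methylbutan-2-yl}oxy)dimethylsilane | CC(C)[C@@H](O[Si](C)(C)C(C)(C)C)Cc1c(OC)cc(F)cc1OCOC | intermediate
10 | prenyl bromide (1-bromo-3-methylbut-2-ene) | CC(C)=CCBr | starting material
11 | {3-[(2S)-2-(tert-butyldimethylsilyloxy)-3-methylbutyl]-6-fluoro-4-methoxy-2-(methoxymethoxy)phenyl}lithium | CC(C)[C@@H](O[Si](C)(C)C(C)(C)C)Cc1c(OC)cc(F)c([Li])c1OCOC | intermediate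
12 | {3-[(2S)-2-(tert-butyldimethylsilyloxy)-3-methylbutyl]-6-fluoro-4-methoxy-2-(methoxymethoxy)phenyl}copper | CC(C)[C@@H](O[Si](C)(C)C(C)(C)C)Cc1c(OC)cc(F)c([Cu])c1OCOC | intermediate
13 | tert-butyl({(2S)-1-[4-fluoro-6-methoxy-2-(methoxymethoxy)-3-(3-methylbut-2-en-1-yl)phenyl]-3-methylbutan-2-yl}oxy)dimethylsilane | CC(C)[C@@H](O[Si](C)(C)C(C)(C)C)Cc1c(OC)cc(F)c(CC=C(C)C)c1OCOC | intermediate
14 | 4-hydroxyphenylacetic acid | OC(=O)Cc1ccc(O)cc1 | starting material
15 | 2-(4-hydroxyphenyl)-N-methoxy-N-methylacetamide | CON(C)C(=O)Cc1ccc(O)cc1 | intermediate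
16 | N-methoxy-2-[4-(methoxymethoxy)phenyl]-N-methylacetamide | CON(C)C(=O)Cc1ccc(OCOC)cc1 | intermediate
17 | {2-fluoro-6-methoxy-4-(methoxymethoxy)-3-(3-methylbut-2-en-1-yl)-5-[(2S)-2-(tert-butyldimethylsilyloxy)-3-methylbutyl]phenyl}lithium | CC(C)[C@@H](O[Si](C)(C)C(C)(C)C)Cc1c(OC)c([Li])c(F)c(CC=C(C)C)c1OCOC | intermediate
18 | lithium 1-{2-fluoro-6-methoxy-4-(methoxymethoxy)-3-(3-methylbut-2-en-1-yl)-5-[(2S)-2-(tert-butyldimethylsilyloxy)-3-methylbutyl]phenyl}-1-[methoxy(methyl)amino]-2-[4-(methoxymethoxy)phenyl]ethan-1-olate | CC(C)[C@@H](O[Si](C)(C)C(C)(C)C)Cc1c(OC)c(C(O[Li])(N(C)OC)Cc2ccc(OCOC)cc2)c(F)c(CC=C(C)C)c1OCOC | intermediate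
19 | 1-{2-fluoro-6-methoxy-4-(methoxymethoxy)-3-(3-methylbut-2-en-1-yl)-5-[(2S)-2-(tert-butyldimethylsilyloxy)-3-methylbutyl]phenyl}-2-[4-(methoxymethoxy)phenyl]ethan-1-one | CC(C)[C@@H](O[Si](C)(C)C(C)(C)C)Cc1c(OC)c(C(=O)Cc2ccc(OCOC)cc2)c(F)c(CC=C(C)C)c1OCOC | intermediate
20 | 1-{2-fluoro-6-methoxy-4-(methoxymethoxy)-3-(3-methylbut-2-en-1-yl)-5-[(2S)-2-(tert-butyldimethylsilyloxy)-3-methylbutyl]phenyl}-3-hydroxy-2-[4-(methoxymethoxy)phenyl]prop-2-en-1-one | COc1c(C[C@H](O[Si](C)(C)C(C)(C)C)C(C)C)c(OCOC)c(CC=C(C)C)c(F)c1C(=O)C(=CO)c1ccc(OCOC)cc1 | intermediate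
21 | potassium enolate of 20 | COc1c(C[C@H](O[Si](C)(C)C(C)(C)C)C(C)C)c(OCOC)c(CC=C(C)C)c(F)c1C(=O)C(=C[O-])c1ccc(OCOC)cc1.[K+] | intermediate
22 | 6-[(2S)-2-(tert-butyldimethylsilyloxy)-3-methylbutyl]-5-methoxy-7-(methoxymethoxy)-3-[4-(methoxymethoxy)phenyl]-8-(3-methylbut-2-en-1-yl)-4H-chromen-4-one | COc1c(C[C@H](O[Si](C)(C)C(C)(C)C)C(C)C)c(OCOC)c(CC=C(C)C)c2occ(-c3ccc(OCOC)cc3)c(=O)c12 | intermediate
23 | 7-hydroxy-6-[(2S)-2-hydroxy-3-methylbutyl]-3-(4-hydroxyphenyl)-5-methoxy-8-(3-methylbut-2-en-1-yl)-4H-chromen-4-one | COc1c(C[C@H](O)C(C)C)c(O)c(CC=C(C)C)c2occ(-c3ccc(O)cc3)c(=O)c12 | target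

**Totals and risks**

Total step count: 13. Longest linear sequence: 10 steps (steps 2, 3, 4, 5, 6, 7, 10, 11, 12, 13, from L-valine).

Steps most likely to fail:

Step 12. The delocalised, weakly nucleophilic enolate oxygen may add too slowly to an electron-rich ring whose carbonyl is twisted out of conjugation by its two ortho substituents, and base-induced deformylation (retro-Claisen) back to 19 may then dominate. The fallback sets out from 19 and uses a harder oxygen nucleophile at the same carbon. Hydroxymethylation of 19 at its benzylic α-carbon (LiHMDS, THF, −78 °C, then monomeric formaldehyde) should give 1-{2-fluoro-6-methoxy-4-(methoxymethoxy)-3-(3-methylbut-2-en-1-yl)-5-[(2S)-2-(tert-butyldimethylsilyloxy)-3-methylbutyl]phenyl}-3-hydroxy-2-[4-(methoxymethoxy)phenyl]propan-1-one F1. Its alkoxide (NaH, THF, 0 °C to rt) would displace the fluoride to give the isoflavanone 6-[(2S)-2-(tert-butyldimethylsilyloxy)-3-methylbutyl]-5-methoxy-7-(methoxymethoxy)-3-[4-(methoxymethoxy)phenyl]-8-(3-methylbut-2-en-1-yl)-2,3-dihydro-4H-chromen-4-one F2 as a mixture of C3 epimers. Dehydrogenation across C2–C3 with DDQ (dioxane, 80 °C) comes back to the route at 22.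

Step 5. Metalation may occur at a fluorine-flanked carbon instead of between the two oxygens, and such an ortho-fluoro aryllithium would lose lithium fluoride at 0 °C (aryne formation). The fallback sets out from 2 and reverses the order of the first two ring substitutions. Metalation under acidity-ruled conditions (s-BuLi, THF, −78 °C), which address the CH between fluorine and OMOM, then transmetalation with CuBr·SMe2 and allylation with 10 should give 1-fluoro-5-methoxy-3-(methoxymethoxy)-2-(3-methylbut-2-en-1-yl)benzene F3. Its only CH flanked by two oxygens is then lithiated (n-BuLi, Et2O, 0 °C) and alkylated with 6 and BF3·OEt2 at −78 °C to give (2S)-1-[4-fluoro-6-methoxy-2-(methoxymethoxy)-3-(3-methylbut-2-en-1-yl)phenyl]-3-methylbutan-2-ol F4. Silylation (TBSCl, imidazole, DMF) comes back to the route at 13.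

Step 10. Proton transfer from the acidic benzylic CH2 of amide 16 to the hindered aryllithium (enolisation) may outrun addition, and the aryllithium may lose LiF if the mixture warms. The fallback sets out from 13 and forms the CH2–aryl bond separately. Aryllithium 17, generated as in step 10, is acylated with the small and less acidic N-methoxy-N-methylacetamide to give the methyl ketone 1-{2-fluoro-6-methoxy-4-(methoxymethoxy)-3-(3-methylbut-2-en-1-yl)-5-[(2S)-2-(tert-butyldimethylsilyloxy)-3-methylbutyl]phenyl}ethan-1-one F5. Palladium-catalysed ketone α-arylation of F5 with 1-bromo-4-(methoxymethoxy)benzene (Pd(OAc)2, XPhos, K3PO4, toluene, 80 °C) comes back to the route at 19.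

**Further compounds**

F1 | step 12 | 1-{2-fluoro-6-methoxy-4-(methoxymethoxy)-3-(3-methylbut-2-en-1-yl)-5-[(2S)-2-(tert-butyldimethylsilyloxy)-3-methylbutyl]phenyl}-3-hydroxy-2-[4-(methoxymethoxy)phenyl]propan-1-one | COc1c(C[C@H](O[Si](C)(C)C(C)(C)C)C(C)C)c(OCOC)c(CC=C(C)C)c(F)c1C(=O)C(CO)c1ccc(OCOC)cc1
F2 | step 12 | 6-[(2S)-2-(tert-butyldimethylsilyloxy)-3-methylbutyl]-5-methoxy-7-(methoxymethoxy)-3-[4-(methoxymethoxy)phenyl]-8-(3-methylbut-2-en-1-yl)-2,3-dihydro-4H-chromen-4-one | COc1c(C[C@H](O[Si](C)(C)C(C)(C)C)C(C)C)c(OCOC)c(CC=C(C)C)c2OCC(c3ccc(OCOC)cc3)C(=O)c12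
F3 | step 5 | 1-fluoro-5-methoxy-3-(methoxymethoxy)-2-(3-methylbut-2-en-1-yl)benzene | COCOc1cc(OC)cc(F)c1CC=C(C)C
F4 | step 5 | (2S)-1-[4-fluoro-6-methoxy-2-(methoxymethoxy)-3-(3-methylbut-2-en-1-yl)phenyl]-3-methylbutan-2-ol | CC(C)[C@@H](O)Cc1c(OC)cc(F)c(CC=C(C)C)c1OCOC
F5 | step 10 | 1-{2-fluoro-6-methoxy-4-(methoxymethoxy)-3-(3-methylbut-2-en-1-yl)-5-[(2S)-2-(tert-butyldimethylsilyloxy)-3-methylbutyl]phenyl}ethan-1-one | CC(=O)c1c(OC)c(C[C@H](O[Si](C)(C)C(C)(C)C)C(C)C)c(OCOC)c(CC=C(C)C)c1F
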